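Ring A (C4a, C5, C6, C7, C8, C8a) bears oxygen at C5, C7 and C8a. It is therefore treated as an aromatised 1,3,5-tricarbonyl chain whose C8a oxygen is already O1 of the pyran, and it is made last by disconnecting C4a–C5. The precursor is an enantiopure 2-aryl-3-benzyloxy-3,4-dihydro-2H-pyran whose enol-ether carbon carries a dioxinonylmethyl arm; both stereocentres come from an Evans syn glycolate aldol. Heating expels acetone, and the acylketene acylates the enol-ether β-carbon, closing and aromatising ring A in one operation. The endocyclic double bond is fixed by cross-coupling, because hemiketal dehydration would place it exocyclic. Selective 7-O-galloylation and hydrogenolysis follow.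

Key step: step 15

Assumption: 3,4,5-tris(benzyloxy)benzoic acid 1 is taken as a catalogue compound (perbenzylated and saponified gallic acid); atom labels such as C4a or C8a are flavan numbers and are also used for the atoms that become them.

Step 1
Reactants: 1 3,4,5-tris(benzyloxy)benzoic acid
Product: 2 3,4,5-tris(benzyloxy)benzoyl chloride
Conditions: (COCl)2, DMF (cat.), CH2Cl2, 0 °C to rt
Reagents that add atoms: oxalyl chloride, O=C(Cl)C(=O)Cl
Why: DMF-catalysed acid chloride formation is mild enough for aryl benzyl ethers, and one batch of 2 serves both step 2 and step 16.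

Step 2
Reactants: 2 3,4,5-tris(benzyloxy)benzoyl chloride
Product: 3 3,4,5-tris(benzyloxy)benzaldehyde
Conditions: LiAlH(Ot-Bu)3 (1.0 equiv), THF, −78 °C
Reagents that add atoms: none
Why: Partial reduction of an aroyl chloride with the bulky, attenuated alkoxyaluminium hydride stops at the aldehyde at low temperature, because the electron-rich aldehyde is reduced much more slowly than the acid chloride.

Step 3
Reactants: 4 (S)-4-benzyl-2-oxazolidinone; 5 benzyloxyacetyl chloride
Product: 6 (S)-4-benzyl-3-[2-(benzyloxy)acetyl]oxazolidin-2-one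
Conditions: n-BuLi, THF, −78 °C; then 5, −78 to 0 °C
Reagents that add atoms: none
Why: Deprotonation and N-acylation with an acid chloride is the standard loading of an Evans auxiliary and leaves its stereocentre untouched.

Step 4
Reactants: 6 (S)-4-benzyl-3-[2-(benzyloxy)acetyl]oxazolidin-2-one; 3 3,4,5-tris(benzyloxy)benzaldehyde
Product: 8 (S)-4-benzyl-3-[(2S,3R)-2-(benzyloxy)-3-hydroxy-3-[3,4,5-tris(benzyloxy)phenyl]propanoyl]oxazolidin-2-one, via boron enolate 7 (not isolated)
Conditions: Bu2BOTf, Et3N, CH2Cl2, −78 to 0 °C; 3, −78 to 0 °C; H2O2, MeOH, pH 7 buffer, 0 °C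
Reagents that add atoms: dibutylboron triflate, CCCCB(CCCC)OS(=O)(=O)C(F)(F)F (its Bu2B group is present in 7 only)
Why: In this Evans syn glycolate aldol, soft enolisation gives the Z boron enolate 7, which reacts through a chair Zimmerman–Traxler transition state on the face away from the auxiliary benzyl group, so the (S)-auxiliary sets (2S,3R), the future C3 and C2 in their 2,3-cis relation.

Step 5
Reactants: 8 (S)-4-benzyl-3-[(2S,3R)-2-(benzyloxy)-3-hydroxy-3-[3,4,5-tris(benzyloxy)phenyl]propanoyl]oxazolidin-2-one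
Product: 9 (2S,3R)-2-(benzyloxy)-3-hydroxy-N-methoxy-N-methyl-3-[3,4,5-tris(benzyloxy)phenyl]propanamide
Conditions: MeNH(OMe)·HCl, AlMe3, THF, −20 to 0 °C
Reagents that add atoms: N,O-dimethylhydroxylamine hydrochloride, CNOC.Cl
Why: Weinreb transamidation with the aluminium amide is assisted by the free β-hydroxyl, releases the auxiliary for recovery and touches neither stereocentre.

Step 6
Reactants: 9 (2S,3R)-2-(benzyloxy)-3-hydroxy-N-methoxy-N-methyl-3-[3,4,5-tris(benzyloxy)phenyl]propanamide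
Product: 10 (2S,3R)-2-(benzyloxy)-N-methoxy-N-methyl-3-[(triethylsilyl)oxy]-3-[3,4,5-tris(benzyloxy)phenyl]propanamide
Conditions: TESCl, imidazole, DMF, 0 °C to rt
Reagents that add atoms: chlorotriethylsilane, CC[Si](Cl)(CC)CC
Why: Routine silylation masks the benzylic hydroxyl, so the aldehyde made next can undergo neither retro-aldol cleavage nor β-elimination.

Step 7
Reactants: 10 (2S,3R)-2-(benzyloxy)-N-methoxy-N-methyl-3-[(triethylsilyl)oxy]-3-[3,4,5-tris(benzyloxy)phenyl]propanamide
Product: 11 (2S,3R)-2-(benzyloxy)-3-[(triethylsilyl)oxy]-3-[3,4,5-tris(benzyloxy)phenyl]propanal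
Conditions: DIBAL-H, THF, −78 °C; Rochelle salt
Reagents that add atoms: none
Why: In this Weinreb amide reduction the chelated tetrahedral aluminium adduct survives until the quench, so reduction stops at the aldehyde, and the cold, non-basic medium keeps the α-alkoxy centre intact.

Step 8
Reactants: 11 (2S,3R)-2-(benzyloxy)-3-[(triethylsilyl)oxy]-3-[3,4,5-tris(benzyloxy)phenyl]propanal
Product: 12 methyl (2E,4R,5R)-4-(benzyloxy)-5-[(triethylsilyl)oxy]-5-[3,4,5-tris(benzyloxy)phenyl]pent-2-enoate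
Conditions: Ph3P=CHCO2Me, CH2Cl2, rt
Reagents that add atoms: methyl (triphenylphosphoranylidene)acetate, COC(=O)C=P(c1ccccc1)(c1ccccc1)c1ccccc1
Why: Wittig olefination with a stabilised, essentially non-basic ylide adds the two carbons that become C4a and C8a without epimerising the α-alkoxy aldehyde, and the alkene geometry is irrelevant because the alkene is saturated next.

Step 9
Reactants: 12 methyl (2E,4R,5R)-4-(benzyloxy)-5-[(triethylsilyl)oxy]-5-[3,4,5-tris(benzyloxy)phenyl]pent-2-enoate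
Product: 13 methyl (4R,5R)-4-(benzyloxy)-5-[(triethylsilyl)oxy]-5-[3,4,5-tris(benzyloxy)phenyl]pentanoate
Conditions: NiCl2·6H2O (0.2 equiv), NaBH4, MeOH–THF, 0 °C
Reagents that add atoms: none
Why: Nickel boride conjugate reduction saturates the enoate without hydrogenolysing benzyl ethers and, unlike single-electron reductants, without expelling the γ-benzyloxy group.

Step 10
Reactants: 13 methyl (4R,5R)-4-(benzyloxy)-5-[(triethylsilyl)oxy]-5-[3,4,5-tris(benzyloxy)phenyl]pentanoate
Product: 15 (5R,6R)-5-(benzyloxy)-6-[3,4,5-tris(benzyloxy)phenyl]tetrahydro-2H-pyran-2-one, via hydroxy ester 14 (not isolated)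
Conditions: PPTS (cat.), MeOH, rt; solvent switch to PhMe, 70 °C
Reagents that add atoms: none
Why: Mild acid methanolysis removes the TES ether and the freed δ-hydroxy ester 14 lactonises by acid-catalysed transesterification as methanol is driven off, PPTS being too weak to ionise the benzylic C–O bond, so both centres are retained.

Step 11
Reactants: 15 (5R,6R)-5-(benzyloxy)-6-[3,4,5-tris(benzyloxy)phenyl]tetrahydro-2H-pyran-2-one
Product: 16 (2R,3R)-3-(benzyloxy)-2-[3,4,5-tris(benzyloxy)phenyl]-3,4-dihydro-2H-pyran-6-yl diphenyl phosphate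
Conditions: KHMDS, (PhO)2P(O)Cl, DMPU, THF, −78 °C
Reagents that add atoms: diphenyl chlorophosphate, O=P(Cl)(Oc1ccccc1)Oc1ccccc1
Why: Kinetic enolisation at the only α-position and O-phosphorylation give the cyclic ketene acetal phosphate, which locks the double bond inside the ring between the future C4a and C8a, and no leaving group sits β to the enolate carbon, so elimination is not possible.

Step 12
Reactants: 16 (2R,3R)-3-(benzyloxy)-2-[3,4,5-tris(benzyloxy)phenyl]-3,4-dihydro-2H-pyran-6-yl diphenyl phosphate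
Product: 17 [(2R,3R)-3-(benzyloxy)-2-[3,4,5-tris(benzyloxy)phenyl]-3,4-dihydro-2H-pyran-6-yl]trimethylstannane
Conditions: (Me3Sn)2, Pd(PPh3)4 (5 mol %), LiCl, THF, reflux
Reagents that add atoms: hexamethylditin, C[Sn](C)(C)[Sn](C)(C)C
Why: Palladium-catalysed coupling of a lactone-derived ketene acetal phosphate with a distannane (Stille-type stannylation) exchanges C–O for C–Sn without moving the alkene.

Step 13
Reactants: 18 2,2,6-trimethyl-4H-1,3-dioxin-4-one
Product: 19 6-(chloromethyl)-2,2-dimethyl-4H-1,3-dioxin-4-one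
Conditions: LDA, THF, −78 °C; C2Cl6
Reagents that add atoms: hexachloroethane, ClC(Cl)(Cl)C(Cl)(Cl)Cl
Why: γ-Deprotonation of the vinylogous ester and positive-chlorine transfer from hexachloroethane to the exocyclic carbon is the standard entry to the 6-halomethyl dioxinone.

Step 14
Reactants: 17 [(2R,3R)-3-(benzyloxy)-2-[3,4,5-tris(benzyloxy)phenyl]-3,4-dihydro-2H-pyran-6-yl]trimethylstannane; 19 6-(chloromethyl)-2,2-dimethyl-4H-1,3-dioxin-4-one
Product: 20 6-{[(2R,3R)-3-(benzyloxy)-2-[3,4,5-tris(benzyloxy)phenyl]-3,4-dihydro-2H-pyran-6-yl]methyl}-2,2-dimethyl-4H-1,3-dioxin-4-one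
Conditions: Pd2(dba)3 (2.5 mol %), AsPh3 (10 mol %), THF, 45 °C; Et3N-deactivated silica
Reagents that add atoms: none
Why: Stille coupling of an α-alkoxyvinylstannane with an allylic chloride (the reactivity class of 4-halocrotonates) forms the C8a–C8 bond at the unhindered CH2 terminus under neutral conditions far below the fragmentation temperature of the dioxinone, so the double bond stays endocyclic.

Step 15
Reactants: 20 6-{[(2R,3R)-3-(benzyloxy)-2-[3,4,5-tris(benzyloxy)phenyl]-3,4-dihydro-2H-pyran-6-yl]methyl}-2,2-dimethyl-4H-1,3-dioxin-4-one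
Product: 23 (2R,3R)-3-(benzyloxy)-2-[3,4,5-tris(benzyloxy)phenyl]chroman-5,7-diol, via acylketene 21 (not isolated), via diketone tautomer 22 (not isolated)
Conditions: anhydrous PhMe (final 0.003 M), reflux (110 °C), syringe-pump addition of 20, slow Ar sweep to carry off acetone
Reagents that add atoms: none
Why: Proposed new method: at about 110 °C the dioxinone undergoes retro-[4+2] loss of acetone to acylketene 21, whose sp carbon (future C5) lies within reach of the electron-rich β-carbon of the cyclic enol ether (future C4a). Ring A closes by a 6-(enolendo)-exo attack of C4a on that carbon, or equivalently by 6π electrocyclisation of the dienylketene C4a=C8a–C8=C7(OH)–C6=C5=O reached by enolising the C7 ketone, and loss of the C4a proton gives diketone 22, which tautomerises irreversibly to the phloroglucinol mono-ether 23. The closest known reaction types are the cycloaddition of acylketenes to vinyl ethers, which begins with the same ketene-carbon to β-carbon bond, the dioxinone thermolysis–aromatisation route to resorcylates and the dienylketene closure of ketene benzannulations; none has been used to acylate a tethered enol ether into a phloroglucinol. No stereocentre is formed, and C2 and C3 are insulated from every charged or sp2 centre, so the aldol-derived configuration is carried through. The step needs C- rather than O-acylation and intra- rather than intermolecular capture: the C8a oxygen is already the ring ether O1 and cannot give a neutral pyrone, collapse of the C7 oxygen onto C8a or a [2+2] closure would build four-membered rings, and high dilution in dry toluene holds back ketene dimerisation, hydrolysis and capture by the phenols of 23.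

Step 16
Reactants: 23 (2R,3R)-3-(benzyloxy)-2-[3,4,5-tris(benzyloxy)phenyl]chroman-5,7-diol; 2 3,4,5-tris(benzyloxy)benzoyl chloride
Product: 24 (2R,3R)-3-(benzyloxy)-5-hydroxy-2-[3,4,5-tris(benzyloxy)phenyl]chroman-7-yl 3,4,5-tris(benzyloxy)benzoate
Conditions: 2 (0.95 equiv, slow addition), i-Pr2NEt, DMAP (5 mol %), CH2Cl2, −40 to 0 °C
Reagents that add atoms: none
Why: DMAP-catalysed O-acylation should favour the 7-OH, which has hydrogen at both ortho positions, over the 5-OH, which is buttressed by the C4 methylene, while slow sub-stoichiometric addition limits double acylation and any 5-ester or diester can be saponified back to 23.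

Step 17
Reactants: 24 (2R,3R)-3-(benzyloxy)-5-hydroxy-2-[3,4,5-tris(benzyloxy)phenyl]chroman-7-yl 3,4,5-tris(benzyloxy)benzoate
Product: 25 (−)-epigallocatechin 7-O-gallate, (2R,3R)-3,5-dihydroxy-2-(3,4,5-trihydroxyphenyl)chroman-7-yl 3,4,5-trihydroxybenzoate
Conditions: H2 (1 atm), Pd(OH)2/C, THF–EtOAc, rt
Reagents that add atoms: none
Why: Catalytic hydrogenolysis removes all seven O-benzyl groups under neutral conditions in a non-nucleophilic solvent, so the aryl gallate is not transesterified, C2 and C3 are not epimerised, and the cyclic C2–O1 bond reacts far more slowly than the benzyl ethers, as is usual for flavan-3-ols.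

Compound list
1 | 3,4,5-tris(benzyloxy)benzoic acid | O=C(O)c1cc(OCc2ccccc2)c(OCc2ccccc2)c(OCc2ccccc2)c1 | starting material
2 | 3,4,5-tris(benzyloxy)benzoyl chloride | O=C(Cl)c1cc(OCc2ccccc2)c(OCc2ccccc2)c(OCc2ccccc2)c1 | intermediate
3 | 3,4,5-tris(benzyloxy)benzaldehyde | O=Cc1cc(OCc2ccccc2)c(OCc2ccccc2)c(OCc2ccccc2)c1 | intermediate
4 | (S)-4-benzyl-2-oxazolidinone | O=C1N[C@@H](Cc2ccccc2)CO1 | starting material
5 | benzyloxyacetyl chloride | O=C(Cl)COCc1ccccc1 | starting material
6 | (S)-4-benzyl-3-[2-(benzyloxy)acetyl]oxazolidin-2-one | O=C(COCc1ccccc1)N1C(=O)OC[C@@H]1Cc1ccccc1 | intermediate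
7 | (Z)-dibutylboron enolate of 6 | CCCCB(CCCC)O/C(=C\OCc1ccccc1)N1C(=O)OC[C@@H]1Cc1ccccc1 | intermediate
8 | (S)-4-benzyl-3-[(2S,3R)-2-(benzyloxy)-3-hydroxy-3-[3,4,5-tris(benzyloxy)phenyl]propanoyl]oxazolidin-2-one | O=C([C@@H](OCc1ccccc1)[C@H](O)c1cc(OCc2ccccc2)c(OCc2ccccc2)c(OCc2ccccc2)c1)N1C(=O)OC[C@@H]1Cc1ccccc1 | intermediate
9 | (2S,3R)-2-(benzyloxy)-3-hydroxy-N-methoxy-N-methyl-3-[3,4,5-tris(benzyloxy)phenyl]propanamide | CON(C)C(=O)[C@@H](OCc1ccccc1)[C@H](O)c1cc(OCc2ccccc2)c(OCc2ccccc2)c(OCc2ccccc2)c1 | intermediate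
10 | (2S,3R)-2-(benzyloxy)-N-methoxy-N-methyl-3-[(triethylsilyl)oxy]-3-[3,4,5-tris(benzyloxy)phenyl]propanamide | CON(C)C(=O)[C@@H](OCc1ccccc1)[C@H](O[Si](CC)(CC)CC)c1cc(OCc2ccccc2)c(OCc2ccccc2)c(OCc2ccccc2)c1 | intermediate
11 | (2S,3R)-2-(benzyloxy)-3-[(triethylsilyl)oxy]-3-[3,4,5-tris(benzyloxy)phenyl]propanal | O=C[C@@H](OCc1ccccc1)[C@H](O[Si](CC)(CC)CC)c1cc(OCc2ccccc2)c(OCc2ccccc2)c(OCc2ccccc2)c1 | intermediate
12 | methyl (2E,4R,5R)-4-(benzyloxy)-5-[(triethylsilyl)oxy]-5-[3,4,5-tris(benzyloxy)phenyl]pent-2-enoate | COC(=O)/C=C/[C@@H](OCc1ccccc1)[C@H](O[Si](CC)(CC)CC)c1cc(OCc2ccccc2)c(OCc2ccccc2)c(OCc2ccccc2)c1 | intermediate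
13 | methyl (4R,5R)-4-(benzyloxy)-5-[(triethylsilyl)oxy]-5-[3,4,5-tris(benzyloxy)phenyl]pentanoate | COC(=O)CC[C@@H](OCc1ccccc1)[C@H](O[Si](CC)(CC)CC)c1cc(OCc2ccccc2)c(OCc2ccccc2)c(OCc2ccccc2)c1 | intermediate
14 | methyl (4R,5R)-4-(benzyloxy)-5-hydroxy-5-[3,4,5-tris(benzyloxy)phenyl]pentanoate | COC(=O)CC[C@@H](OCc1ccccc1)[C@H](O)c1cc(OCc2ccccc2)c(OCc2ccccc2)c(OCc2ccccc2)c1 | intermediate
15 | (5R,6R)-5-(benzyloxy)-6-[3,4,5-tris(benzyloxy)phenyl]tetrahydro-2H-pyran-2-one | O=C1CC[C@@H](OCc2ccccc2)[C@@H](c2cc(OCc3ccccc3)c(OCc3ccccc3)c(OCc3ccccc3)c2)O1 | intermediate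
16 | (2R,3R)-3-(benzyloxy)-2-[3,4,5-tris(benzyloxy)phenyl]-3,4-dihydro-2H-pyran-6-yl diphenyl phosphate | O=P(Oc1ccccc1)(Oc1ccccc1)OC1=CC[C@@H](OCc2ccccc2)[C@@H](c2cc(OCc3ccccc3)c(OCc3ccccc3)c(OCc3ccccc3)c2)O1 | intermediate
17 | [(2R,3R)-3-(benzyloxy)-2-[3,4,5-tris(benzyloxy)phenyl]-3,4-dihydro-2H-pyran-6-yl]trimethylstannane | C[Sn](C)(C)C1=CC[C@@H](OCc2ccccc2)[C@@H](c2cc(OCc3ccccc3)c(OCc3ccccc3)c(OCc3ccccc3)c2)O1 | intermediate
18 | 2,2,6-trimethyl-4H-1,3-dioxin-4-one | CC1=CC(=O)OC(C)(C)O1 | starting material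
19 | 6-(chloromethyl)-2,2-dimethyl-4H-1,3-dioxin-4-one | ClCC1=CC(=O)OC(C)(C)O1 | intermediate
20 | 6-{[(2R,3R)-3-(benzyloxy)-2-[3,4,5-tris(benzyloxy)phenyl]-3,4-dihydro-2H-pyran-6-yl]methyl}-2,2-dimethyl-4H-1,3-dioxin-4-one | CC1(C)OC(=O)C=C(CC2=CC[C@@H](OCc3ccccc3)[C@@H](c3cc(OCc4ccccc4)c(OCc4ccccc4)c(OCc4ccccc4)c3)O2)O1 | intermediate
21 | 4-[(2R,3R)-3-(benzyloxy)-2-[3,4,5-tris(benzyloxy)phenyl]-3,4-dihydro-2H-pyran-6-yl]but-1-ene-1,3-dione (acylketene) | O=C=CC(=O)CC1=CC[C@@H](OCc2ccccc2)[C@@H](c2cc(OCc3ccccc3)c(OCc3ccccc3)c(OCc3ccccc3)c2)O1 | intermediate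
22 | (2R,3R)-3-(benzyloxy)-2-[3,4,5-tris(benzyloxy)phenyl]-3,4,6,8-tetrahydro-2H-chromene-5,7-dione | O=C1CC(=O)C2=C(C1)O[C@H](c1cc(OCc3ccccc3)c(OCc3ccccc3)c(OCc3ccccc3)c1)[C@H](OCc1ccccc1)C2 | intermediate
23 | (2R,3R)-3-(benzyloxy)-2-[3,4,5-tris(benzyloxy)phenyl]chroman-5,7-diol | Oc1cc(O)c2c(c1)O[C@H](c1cc(OCc3ccccc3)c(OCc3ccccc3)c(OCc3ccccc3)c1)[C@H](OCc1ccccc1)C2 | intermediate
24 | (2R,3R)-3-(benzyloxy)-5-hydroxy-2-[3,4,5-tris(benzyloxy)phenyl]chroman-7-yl 3,4,5-tris(benzyloxy)benzoate | O=C(Oc1cc(O)c2c(c1)O[C@H](c1cc(OCc3ccccc3)c(OCc3ccccc3)c(OCc3ccccc3)c1)[C@H](OCc1ccccc1)C2)c1cc(OCc2ccccc2)c(OCc2ccccc2)c(OCc2ccccc2)c1 | intermediate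
25 | (−)-epigallocatechin 7-O-gallate, (2R,3R)-3,5-dihydroxy-2-(3,4,5-trihydroxyphenyl)chroman-7-yl 3,4,5-trihydroxybenzoate | O=C(Oc1cc(O)c2c(c1)O[C@H](c1cc(O)c(O)c(O)c1)[C@H](O)C2)c1cc(O)c(O)c(O)c1 | target

Total step count: 17.
Longest linear sequence: 15 steps, from 1 to 25 through steps 1, 2, 4–12 and 14–17. Steps 3 and 13 are side branches.

Steps most likely to fail

1. Step 15. The ketene may be lost to dimerisation, to hydrolysis followed by decarboxylation, or to O-acylation of product phenols before C4a attacks. Proton-catalysed drift of the enol-ether double bond into the conjugated exocyclic position would also slow the closure. The fallback uses known chemistry and sets out from 16. Negishi methylation (MeZnCl, Pd(PPh3)4, THF) should give (2R,3R)-3-(benzyloxy)-6-methyl-2-[3,4,5-tris(benzyloxy)phenyl]-3,4-dihydro-2H-pyran F1. This is an enol ether with a nucleophilic ring carbon (future C4a) and an α′-methyl group (future C8). Malonyl dichloride (Et2O, −20 °C to rt) then acylates both carbons, as in the Effenberger synthesis of phloroglucinols from enol ethers, and delivers C5–C6–C7 in a [3+3] sense. The fallback comes back to the route at 23.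

2. Step 14. Three processes could erode the coupling: slow transmetalation, protodestannylation of the acid-sensitive α-alkoxyvinylstannane, and migration of the skipped double bond into conjugation during reaction or purification. The fallback reverses the polarity. It sets out from 16 and 19 and bypasses the stannane. Zinc insertion into 19 (Zn, LiCl, THF, 0 °C) should give the vinylogous Reformatsky reagent [(2,2-dimethyl-4-oxo-4H-1,3-dioxin-6-yl)methyl]zinc chloride F2. Negishi coupling with 16 (Pd(PPh3)4, THF, rt to 45 °C) joins it at the CH2 carbon, which keeps the dioxinone conjugated. The fallback comes back to the route at 20.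

3. Step 16. The two phenols may not be discriminated well enough, and over-acylation may occur. The fallback replaces direct acylation by a protecting-group relay and sets out from 23.
   - The very bulky TIPSCl (imidazole, DMF, 0 °C) should silylate the unflanked 7-OH to give (2R,3R)-3-(benzyloxy)-7-[(triisopropylsilyl)oxy]-2-[3,4,5-tris(benzyloxy)phenyl]chroman-5-ol F3.
   - Neutral Mitsunobu benzylation of the 5-OH (BnOH, PPh3, DIAD, THF) gives the 5-benzyl 7-silyl diether F4.
   - TBAF buffered with AcOH frees (2R,3R)-3,5-bis(benzyloxy)-2-[3,4,5-tris(benzyloxy)phenyl]chroman-7-ol F5.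
   - Acylation with 2 (i-Pr2NEt, DMAP, CH2Cl2) is now unambiguous and gives the octabenzyl ester F6.
   - Hydrogenolysis under the conditions of step 17 comes back to the route at 25.

Further compounds
F1 | step 15 | (2R,3R)-3-(benzyloxy)-6-methyl-2-[3,4,5-tris(benzyloxy)phenyl]-3,4-dihydro-2H-pyran | CC1=CC[C@@H](OCc2ccccc2)[C@@H](c2cc(OCc3ccccc3)c(OCc3ccccc3)c(OCc3ccccc3)c2)O1
F2 | step 14 | [(2,2-dimethyl-4-oxo-4H-1,3-dioxin-6-yl)methyl]zinc chloride | Cl[Zn]CC1=CC(=O)OC(C)(C)O1
F3 | step 16 | (2R,3R)-3-(benzyloxy)-7-[(triisopropylsilyl)oxy]-2-[3,4,5-tris(benzyloxy)phenyl]chroman-5-ol | CC(C)[Si](Oc1cc(O)c2c(c1)O[C@H](c1cc(OCc3ccccc3)c(OCc3ccccc3)c(OCc3ccccc3)c1)[C@H](OCc1ccccc1)C2)(C(C)C)C(C)C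
F4 | step 16 | {[(2R,3R)-3,5-bis(benzyloxy)-2-[3,4,5-tris(benzyloxy)phenyl]chroman-7-yl]oxy}triisopropylsilane | CC(C)[Si](Oc1cc(OCc3ccccc3)c2c(c1)O[C@H](c1cc(OCc3ccccc3)c(OCc3ccccc3)c(OCc3ccccc3)c1)[C@H](OCc1ccccc1)C2)(C(C)C)C(C)C
F5 | step 16 | (2R,3R)-3,5-bis(benzyloxy)-2-[3,4,5-tris(benzyloxy)phenyl]chroman-7-ol | Oc1cc(OCc3ccccc3)c2c(c1)O[C@H](c1cc(OCc3ccccc3)c(OCc3ccccc3)c(OCc3ccccc3)c1)[C@H](OCc1ccccc1)C2
F6 | step 16 | (2R,3R)-3,5-bis(benzyloxy)-2-[3,4,5-tris(benzyloxy)phenyl]chroman-7-yl 3,4,5-tris(benzyloxy)benzoate | O=C(Oc1cc(OCc3ccccc3)c2c(c1)O[C@H](c1cc(OCc3ccccc3)c(OCc3ccccc3)c(OCc3ccccc3)c1)[C@H](OCc1ccccc1)C2)c1cc(OCc2ccccc2)c(OCc2ccccc2)c(OCc2ccccc2)c1
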